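**Retrosynthetic overview**

- Target ⇐ triol (formate on the primary allylic OH, then two acetates) ⇐ one i-Bu2AlH reduction of a cis-fused bicyclic enone–ester–acetate.
- Both rings form together: an intramolecular Diels–Alder reaction of a 2-silyloxydiene (C1–C4) with the sulfonyl-capped alkene (C5=C6) of a dienoate makes C1–C6 and C4–C5. Ring A is the cycloaddition ring and ring B the tether ring; loss of sulfinate then gives the C4=C5 enone.
- Cycloaddition precursor ⇐ cross-metathesis with ethyl vinyl ketone ⇐ catalytic asymmetric (Z)-crotylboration (sets C9 and C10) of a dienoate aldehyde.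
- C7=C11 geometry ⇐ (E)-enol tosylate of a 2-methyl β-keto ester, then Heck coupling with phenyl vinyl sulfone; β-keto ester ⇐ 4,4-dimethoxybutan-2-one, dimethyl carbonate and MeI.

Assumption: the locants C1–C13 used in the comments are cadinane locants. Ring A = C1–C6 (C3–O, C4–CH3, C4=C5); ring B = C1, C6–C10 (C7=C11, C9–O, C10–CH3); C12 = CH2O and C13 = CH3 on C11.

**Route**

Step 1
Reactants: 1 4,4-dimethoxybutan-2-one; 2 dimethyl carbonate
Product: 3 methyl 5,5-dimethoxy-3-oxopentanoate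
Conditions: NaH, THF, reflux; then AcOH
Reagents that add atoms: none
Why: Crossed Claisen condensation in which the methyl-side enolate of the ketone is acylated by the carbonate and the doubly stabilised β-keto ester enolate drives the equilibrium; no stereocentre is formed.

Step 2
Reactants: 3 methyl 5,5-dimethoxy-3-oxopentanoate
Product: 4 methyl 5,5-dimethoxy-2-methyl-3-oxopentanoate (racemic)
Conditions: MeI, K2CO3, acetone, rt
Reagents that add atoms: iodomethane, CI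
Why: C-alkylation of the β-keto ester enolate under mild carbonate conditions that spare the acetal; the new centre is racemic and is erased in step 3.

Step 3
Reactants: 4 methyl 5,5-dimethoxy-2-methyl-3-oxopentanoate
Product: 5 methyl (2E)-5,5-dimethoxy-2-methyl-3-[(4-methylphenyl)sulfonyloxy]pent-2-enoate
Conditions: TsCl, N-methylimidazole, Et3N, MeCN, 0 °C to rt
Reagents that add atoms: 4-methylbenzenesulfonyl chloride, Cc1ccc(cc1)S(=O)(=O)Cl
Why: Tanabe-type enol tosylation under non-chelating amine conditions traps the enolate as the (E)-enol tosylate (OTs anti to CO2Me), which fixes the later C7=C11 geometry.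

Step 4
Reactants: 5 methyl (2E)-5,5-dimethoxy-2-methyl-3-[(4-methylphenyl)sulfonyloxy]pent-2-enoate; 6 phenyl vinyl sulfone
Product: 7 methyl (2E,4E)-3-(2,2-dimethoxyethyl)-2-methyl-5-(phenylsulfonyl)penta-2,4-dienoate
Conditions: PdCl2(cod) (5 mol %), (t-Bu)3P·HBF4, Cy2NMe, LiCl, DMF, 100 °C
Reagents that add atoms: none
Why: Mizoroki–Heck reaction of the activated alkenyl tosylate at the terminal carbon of the vinyl sulfone; oxidative addition and insertion retain the enoate geometry and syn β-hydride elimination gives the trans alkenyl sulfone.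

Step 5
Reactants: 7 methyl (2E,4E)-3-(2,2-dimethoxyethyl)-2-methyl-5-(phenylsulfonyl)penta-2,4-dienoate
Product: 8 methyl (2E,4E)-2-methyl-3-(2-oxoethyl)-5-(phenylsulfonyl)penta-2,4-dienoate
Conditions: TFA, H2O, CH2Cl2, 0 °C; used crude
Reagents that add atoms: water, O
Why: Acid-catalysed acetal hydrolysis, kept cold and brief so that the β,γ-unsaturated aldehyde does not isomerise; no stereocentre is involved.

Step 6
Reactants: 8 methyl (2E,4E)-2-methyl-3-(2-oxoethyl)-5-(phenylsulfonyl)penta-2,4-dienoate; 9 2-[(2Z)-but-2-en-1-yl]-4,4,5,5-tetramethyl-1,3,2-dioxaborolane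
Product: 10 methyl (2E,4E)-3-[(2S,3S)-2-hydroxy-3-methylpent-4-en-1-yl]-2-methyl-5-(phenylsulfonyl)penta-2,4-dienoate
Conditions: (R)-TRIP [(R)-3,3'-bis(2,4,6-triisopropylphenyl)-1,1'-binaphthyl-2,2'-diyl hydrogen phosphate] (5 mol %), 4 Å MS, toluene, −30 °C
Reagents that add atoms: none
Why: Chiral phosphoric acid-catalysed crotylboration through a closed chair transition state, in which the (Z)-crotyl group gives the syn adduct and the (R)-catalyst is expected to direct addition to the Re face of the aldehyde, setting C9 and C10 (both S).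

Step 7
Reactants: 10 methyl (2E,4E)-3-[(2S,3S)-2-hydroxy-3-methylpent-4-en-1-yl]-2-methyl-5-(phenylsulfonyl)penta-2,4-dienoate
Product: 11 methyl (2E,4E)-3-[(2S,3S)-2-acetoxy-3-methylpent-4-en-1-yl]-2-methyl-5-(phenylsulfonyl)penta-2,4-dienoate
Conditions: Ac2O, pyridine, DMAP (cat.), CH2Cl2, 0 °C
Reagents that add atoms: acetic anhydride, CC(=O)OC(C)=O
Why: O-acylation of the secondary alcohol, done at once because the free δ-hydroxy (Z)-enoate would lactonise; the stereocentres are untouched.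

Step 8
Reactants: 11 methyl (2E,4E)-3-[(2S,3S)-2-acetoxy-3-methylpent-4-en-1-yl]-2-methyl-5-(phenylsulfonyl)penta-2,4-dienoate; 12 pent-1-en-3-one
Product: 13 methyl (2E,4E)-3-[(2S,3S,4E)-2-acetoxy-3-methyl-6-oxooct-4-en-1-yl]-2-methyl-5-(phenylsulfonyl)penta-2,4-dienoate
Conditions: 12 (4 equiv), second-generation Hoveyda–Grubbs catalyst (5 mol %), CH2Cl2, 40 °C
Reagents that add atoms: none
Why: Olefin cross-metathesis of the terminal alkene with excess enone gives the (E)-enone, while the internal alkenyl sulfone and the tetrasubstituted enoate are spectators toward the ruthenium carbene.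

Step 9
Reactants: 13 methyl (2E,4E)-3-[(2S,3S,4E)-2-acetoxy-3-methyl-6-oxooct-4-en-1-yl]-2-methyl-5-(phenylsulfonyl)penta-2,4-dienoate
Product: 16 methyl (2E)-2-[(3S,4S,4aR,8aR)-3-acetoxy-4,7-dimethyl-6-oxo-3,4,4a,5,6,8a-hexahydronaphthalen-1(2H)-ylidene]propanoate, via silyl dienol ether 14 (not isolated), via sulfonyl cycloadduct 15 (not isolated)
Conditions: TBSOTf (1.3 equiv), Et3N, CH2Cl2, −78 to 0 °C; then toluene, 90 °C; then Bu4NF (1.1 equiv), THF, 0 °C
Reagents that add atoms: none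
Why: Soft enolisation gives the 2-silyloxydiene, which undergoes an intramolecular Diels–Alder reaction with the sulfone-bearing alkene (ring A) across the four-atom tether (ring B), where the planar s-trans dienoate puts C5 axial on ring B (cis fusion at C1 and C6) and the equatorial C10 methyl selects the diene face; fluoride then frees the ketone and E1cB loss of sulfinate gives the C4=C5 enone.

Step 10
Reactants: 16 methyl (2E)-2-[(3S,4S,4aR,8aR)-3-acetoxy-4,7-dimethyl-6-oxo-3,4,4a,5,6,8a-hexahydronaphthalen-1(2H)-ylidene]propanoate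
Product: 17 (2E)-2-[(3S,4S,4aR,6S,8aR)-3,6-dihydroxy-4,7-dimethyl-3,4,4a,5,6,8a-hexahydronaphthalen-1(2H)-ylidene]propan-1-ol
Conditions: i-Bu2AlH (8 equiv), CH2Cl2, −78 to −20 °C; Rochelle salt work-up
Reagents that add atoms: none
Why: i-Bu2AlH does the 1,2-reduction of the enone, reduces the methyl ester to the allylic alcohol and cleaves the acetate, with hydride reaching C3 anti to the axial C1–C10 bond of the cis-decalin to give the 3S alcohol (C3–O cis to C10).

Step 11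
Reactants: 17 (2E)-2-[(3S,4S,4aR,6S,8aR)-3,6-dihydroxy-4,7-dimethyl-3,4,4a,5,6,8a-hexahydronaphthalen-1(2H)-ylidene]propan-1-ol
Product: 18 (2E)-2-[(3S,4S,4aR,6S,8aR)-3,6-dihydroxy-4,7-dimethyl-3,4,4a,5,6,8a-hexahydronaphthalen-1(2H)-ylidene]propyl formate
Conditions: HCO2CH2CF3 (3 equiv), THF, 40 °C
Reagents that add atoms: 2,2,2-trifluoroethyl formate, O=COCC(F)(F)F
Why: Chemoselective formylation by transesterification, which is much faster at the unhindered primary allylic alcohol than at the two secondary alcohols; no stereocentre changes.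

Step 12
Reactants: 18 (2E)-2-[(3S,4S,4aR,6S,8aR)-3,6-dihydroxy-4,7-dimethyl-3,4,4a,5,6,8a-hexahydronaphthalen-1(2H)-ylidene]propyl formate
Product: 19 (2E)-2-[(3S,4S,4aR,6S,8aR)-3,6-diacetoxy-4,7-dimethyl-3,4,4a,5,6,8a-hexahydronaphthalen-1(2H)-ylidene]propyl formate
Conditions: Ac2O, pyridine, rt
Reagents that add atoms: acetic anhydride, CC(=O)OC(C)=O
Why: Acetylation of both secondary alcohols with retention, run without DMAP so that the formate does not exchange.

**Compound list**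

1 | 4,4-dimethoxybutan-2-one | CC(=O)CC(OC)OC | starting material
2 | dimethyl carbonate | COC(=O)OC | starting material
3 | methyl 5,5-dimethoxy-3-oxopentanoate | COC(=O)CC(=O)CC(OC)OC | intermediate
4 | methyl 5,5-dimethoxy-2-methyl-3-oxopentanoate (racemic) | COC(=O)C(C)C(=O)CC(OC)OC | intermediate
5 | methyl (2E)-5,5-dimethoxy-2-methyl-3-[(4-methylphenyl)sulfonyloxy]pent-2-enoate | COC(=O)/C(C)=C(/OS(=O)(=O)c1ccc(C)cc1)CC(OC)OC | intermediate
6 | phenyl vinyl sulfone | C=CS(=O)(=O)c1ccccc1 | starting material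
7 | methyl (2E,4E)-3-(2,2-dimethoxyethyl)-2-methyl-5-(phenylsulfonyl)penta-2,4-dienoate | COC(=O)/C(C)=C(/C=C/S(=O)(=O)c1ccccc1)CC(OC)OC | intermediate
8 | methyl (2E,4E)-2-methyl-3-(2-oxoethyl)-5-(phenylsulfonyl)penta-2,4-dienoate | COC(=O)/C(C)=C(/C=C/S(=O)(=O)c1ccccc1)CC=O | intermediate
9 | 2-[(2Z)-but-2-en-1-yl]-4,4,5,5-tetramethyl-1,3,2-dioxaborolane | C/C=C\CB1OC(C)(C)C(C)(C)O1 | starting material
10 | methyl (2E,4E)-3-[(2S,3S)-2-hydroxy-3-methylpent-4-en-1-yl]-2-methyl-5-(phenylsulfonyl)penta-2,4-dienoate | COC(=O)/C(C)=C(/C=C/S(=O)(=O)c1ccccc1)C[C@H](O)[C@@H](C)C=C | intermediate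
11 | methyl (2E,4E)-3-[(2S,3S)-2-acetoxy-3-methylpent-4-en-1-yl]-2-methyl-5-(phenylsulfonyl)penta-2,4-dienoate | COC(=O)/C(C)=C(/C=C/S(=O)(=O)c1ccccc1)C[C@H](OC(C)=O)[C@@H](C)C=C | intermediate
12 | pent-1-en-3-one (ethyl vinyl ketone) | CCC(=O)C=C | starting material
13 | methyl (2E,4E)-3-[(2S,3S,4E)-2-acetoxy-3-methyl-6-oxooct-4-en-1-yl]-2-methyl-5-(phenylsulfonyl)penta-2,4-dienoate | COC(=O)/C(C)=C(/C=C/S(=O)(=O)c1ccccc1)C[C@H](OC(C)=O)[C@@H](C)/C=C/C(=O)CC | intermediate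
14 | methyl (2E,4E)-3-[(2S,3S,4E,6Z)-2-acetoxy-6-(tert-butyldimethylsilyloxy)-3-methylocta-4,6-dien-1-yl]-2-methyl-5-(phenylsulfonyl)penta-2,4-dienoate | COC(=O)/C(C)=C(/C=C/S(=O)(=O)c1ccccc1)C[C@H](OC(C)=O)[C@@H](C)/C=C/C(O[Si](C)(C)C(C)(C)C)=C/C | intermediate (not isolated)
15 | methyl (2E)-2-[(3S,4S,4aR,7S,8S,8aS)-3-acetoxy-6-(tert-butyldimethylsilyloxy)-4,7-dimethyl-8-(phenylsulfonyl)-3,4,4a,7,8,8a-hexahydronaphthalen-1(2H)-ylidene]propanoate (cis-fused) | CC(C)(C)[Si](C)(C)OC1=C[C@H]2[C@H](C)[C@@H](OC(C)=O)C/C(=C(/C)C(=O)OC)[C@H]2[C@H](S(=O)(=O)c2ccccc2)[C@H]1C | intermediate (not isolated)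
16 | methyl (2E)-2-[(3S,4S,4aR,8aR)-3-acetoxy-4,7-dimethyl-6-oxo-3,4,4a,5,6,8a-hexahydronaphthalen-1(2H)-ylidene]propanoate | O=C1C[C@H]2[C@H](C)[C@@H](OC(C)=O)C/C(=C(/C)C(=O)OC)[C@H]2C=C1C | intermediate
17 | (2E)-2-[(3S,4S,4aR,6S,8aR)-3,6-dihydroxy-4,7-dimethyl-3,4,4a,5,6,8a-hexahydronaphthalen-1(2H)-ylidene]propan-1-ol | O[C@H]1C[C@H]2[C@H](C)[C@@H](O)C/C(=C(/C)CO)[C@H]2C=C1C | intermediate
18 | (2E)-2-[(3S,4S,4aR,6S,8aR)-3,6-dihydroxy-4,7-dimethyl-3,4,4a,5,6,8a-hexahydronaphthalen-1(2H)-ylidene]propyl formate | O[C@H]1C[C@H]2[C@H](C)[C@@H](O)C/C(=C(/C)COC=O)[C@H]2C=C1C | intermediate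
19 | (2E)-2-[(3S,4S,4aR,6S,8aR)-3,6-diacetoxy-4,7-dimethyl-3,4,4a,5,6,8a-hexahydronaphthalen-1(2H)-ylidene]propyl formate | CC(=O)O[C@H]1C[C@H]2[C@H](C)[C@@H](OC(C)=O)C/C(=C(/C)COC=O)[C@H]2C=C1C | target

**Step count and risks**

Total step count: 12. Longest linear sequence: 12 steps (1 to 19).

Three steps most likely to fail:

Step 9 (bicyclisation). Risks: slow or unselective cycloaddition, and base-induced isomerisation of the skipped dienone 16 at the fluoride stage. Fallback: sets out from 5 and comes back at 17, using the classical diene/dienophile partition. Heck coupling of 5 with (1E)-2-methylbuta-1,3-dien-1-yl acetate (PdCl2(cod), (t-Bu)3P·HBF4, Cy2NMe, DMF) gives the trienyl acetate acetal F1. TFA/H2O gives the aldehyde F2. Crotylboration with 9 under the step 6 conditions gives the syn alcohol F3, and Ac2O/pyridine gives the acetate F4. Heating F4 (toluene, BHT, 180 °C) brings about the intramolecular Diels–Alder reaction of the 1-acetoxydiene with the terminal vinyl group, which sets C3–OAc cis to C7 through the E,E-diene and gives the bicyclic diacetate ester F5. i-Bu2AlH then gives 17.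

Step 6 (crotylboration). Risks: lability of aldehyde 8, modest enantioselectivity with an aliphatic aldehyde, and lactonisation of 10. Fallback: sets out from 8 and comes back at 13, replacing crotylboration and metathesis by aldol and olefination. Titanium enolate aldol of 8 with (4R)-4-benzyl-3-propanoyl-1,3-thiazolidine-2-thione (TiCl4, i-Pr2NEt, NMP, CH2Cl2, −78 °C) gives the syn aldol adduct F6. Ac2O/pyridine gives the acetate F7. i-Bu2AlH at −78 °C releases the auxiliary and gives the aldehyde F8. Horner–Wadsworth–Emmons reaction of F8 with diethyl (2-oxobutyl)phosphonate (Ba(OH)2, THF/H2O) gives 13.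

Step 10 (reduction). Risk: the wrong face at C3. Fallback: sets out from 16 and comes back at 17. If hydride delivery gives mainly the C3 epimer, that epimer is made cleanly with NaBH4 and CeCl3·7H2O (MeOH, −78 °C), which leaves both esters intact and gives the 6R alcohol F9. Mitsunobu inversion (PPh3, DIAD, 4-nitrobenzoic acid) gives the 4-nitrobenzoate F10. i-Bu2AlH then cleaves the three esters and reduces the methyl ester to give 17.

**Further compounds**

F1 | step 9 | methyl (2E,4E,6E)-7-acetoxy-3-(2,2-dimethoxyethyl)-2,6-dimethylhepta-2,4,6-trienoate | COC(=O)/C(C)=C(/C=C/C(C)=C/OC(C)=O)CC(OC)OC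
F2 | step 9 | methyl (2E,4E,6E)-7-acetoxy-2,6-dimethyl-3-(2-oxoethyl)hepta-2,4,6-trienoate | COC(=O)/C(C)=C(/C=C/C(C)=C/OC(C)=O)CC=O
F3 | step 9 | methyl (2E,4E,6E)-7-acetoxy-3-[(2S,3S)-2-hydroxy-3-methylpent-4-en-1-yl]-2,6-dimethylhepta-2,4,6-trienoate | COC(=O)/C(C)=C(/C=C/C(C)=C/OC(C)=O)C[C@H](O)[C@@H](C)C=C
F4 | step 9 | methyl (2E,4E,6E)-7-acetoxy-3-[(2S,3S)-2-acetoxy-3-methylpent-4-en-1-yl]-2,6-dimethylhepta-2,4,6-trienoate | COC(=O)/C(C)=C(/C=C/C(C)=C/OC(C)=O)C[C@H](OC(C)=O)[C@@H](C)C=C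
F5 | step 9 | methyl (2E)-2-[(3S,4S,4aR,6S,8aR)-3,6-diacetoxy-4,7-dimethyl-3,4,4a,5,6,8a-hexahydronaphthalen-1(2H)-ylidene]propanoate | CC(=O)O[C@H]1C[C@H]2[C@H](C)[C@@H](OC(C)=O)C/C(=C(/C)C(=O)OC)[C@H]2C=C1C
F6 | step 6 | methyl (2E,4E)-3-{(2S,3R)-4-[(4R)-4-benzyl-2-sulfanylidene-1,3-thiazolidin-3-yl]-2-hydroxy-3-methyl-4-oxobutyl}-2-methyl-5-(phenylsulfonyl)penta-2,4-dienoate | COC(=O)/C(C)=C(/C=C/S(=O)(=O)c1ccccc1)C[C@H](O)[C@@H](C)C(=O)N1C(=S)SC[C@H]1Cc1ccccc1
F7 | step 6 | methyl (2E,4E)-3-{(2S,3R)-2-acetoxy-4-[(4R)-4-benzyl-2-sulfanylidene-1,3-thiazolidin-3-yl]-3-methyl-4-oxobutyl}-2-methyl-5-(phenylsulfonyl)penta-2,4-dienoate | COC(=O)/C(C)=C(/C=C/S(=O)(=O)c1ccccc1)C[C@H](OC(C)=O)[C@@H](C)C(=O)N1C(=S)SC[C@H]1Cc1ccccc1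
F8 | step 6 | methyl (2E,4E)-3-[(2S,3R)-2-acetoxy-3-methyl-4-oxobutyl]-2-methyl-5-(phenylsulfonyl)penta-2,4-dienoate | COC(=O)/C(C)=C(/C=C/S(=O)(=O)c1ccccc1)C[C@H](OC(C)=O)[C@@H](C)C=O
F9 | step 10 | methyl (2E)-2-[(3S,4S,4aR,6R,8aR)-3-acetoxy-6-hydroxy-4,7-dimethyl-3,4,4a,5,6,8a-hexahydronaphthalen-1(2H)-ylidene]propanoate | O[C@@H]1C[C@H]2[C@H](C)[C@@H](OC(C)=O)C/C(=C(/C)C(=O)OC)[C@H]2C=C1C
F10 | step 10 | methyl (2E)-2-[(3S,4S,4aR,6S,8aR)-3-acetoxy-4,7-dimethyl-6-(4-nitrobenzoyloxy)-3,4,4a,5,6,8a-hexahydronaphthalen-1(2H)-ylidene]propanoate | O=C(O[C@H]1C[C@H]2[C@H](C)[C@@H](OC(C)=O)C/C(=C(/C)C(=O)OC)[C@H]2C=C1C)c1ccc(cc1)[N+](=O)[O-]
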